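All runs were generated by integration with made-up constants; noise was put on by code.

Z is what the two orders ask about, and Z needs E, so the rate to watch is not the rate at which X disappears. By the last reading the ochre flask had lost 98.4% of its X charge, yet its E amounted to 80.0% of that charge, which is less, so some X leaves without E.

| flask | X | E | time |
|---|---|---|---|
| violet | 0.400 M | 0.480 M |  |
| ochre | 0.600 M | 0.480 M |  |
| blue | 0.400 M | 0.960 M |  |
| teal | 0.160 M | 0.240 M | 7.6 min |

| violet run: time / min | violet run: [X] / M | ochre run: time / min | ochre run: [X] / M | blue run: time / min | blue run: [X] / M |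
|---|---|---|---|---|---|
| 0.34 | 0.2977 | 0.34 | 0.4239 | 0.34 | 0.2783 |
| 1.0 | 0.1857 | 1.0 | 0.2495 | 1.0 | 0.1548 |
| 2.0 | 0.1042 | 2.0 | 0.1313 | 2.0 | 0.0732 |
| 3.1 | 0.0587 | 3.1 | 0.0788 | 3.1 | 0.0318 |
| 4.4 | 0.0339 | 4.4 | 0.0426 | 4.4 | 0.0120 |
| 5.9 | 0.0143 | 5.9 | 0.0212 | 5.9 | 0.0071 |
| 7.6 | 0.0099 | 7.6 | 0.0099 | 7.6 | 0.0033 |

(scatter of a reading: 0.002 M)

1. the power of [E] that the first rate follows, about the charge of the violet run; measure it at two percent of X made into Z
2. the power of [X] that the first rate follows, about the charge of the violet run; measure it at two percent of X made into Z (one fixed amount of Z, the same in the runs compared)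
3. X in the teal run at 7.6 min, as a share of the X charged

- Overall: X + E -> Z.
- Constant volume, constant temperature.
- "The second partner" is E.
- An order is taken over about fifteen percent of the charge, up and down.

From the share of X left at the first reading you get a loss constant: the natural log of charge over reading, divided by the time, which is an average over that first stretch and carries the scatter of the reading.

Turn E up first. By hand, twice the E should double the road to Z and raise the loss constant by that road's part. Here is what the flasks do:

violet: 74.4% left, loss constant 0.869 min⁻¹

blue: 69.6% left, loss constant 1.07 min⁻¹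

The loss constant gained per molar of E, which I call the E slope, reads 0.413 M⁻¹ min⁻¹ from these two flasks. With E near its charge, this road is pseudo-first-order in X. Over that first stretch of the violet flask it carries 0.198 min⁻¹, about a quarter of the loss constant there. If Z comes by this road, the rate of Z is the E slope times E times X, so in my reckoning the order in E is one.

Now turn X up. By hand, the rate of Z should follow X. The ochre flask's loss constant is 1.02 min⁻¹, higher at the same E, so X also leaves faster when there is more of it. I read that extra loss as a road without E, so I do not count it as Z, and my order in X is one.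

The forecast gives 0.25 for E, 1.35 for X and 2.7% for teal, with this line for E: “E order ≈ 0.215/0.885 ≈ 0.24”. We part on both orders. For teal I make no reckoning of my own.

    X + E → Z + L (0.4782 M⁻¹ min⁻¹)
    2 X → Xa (0.5226 M⁻¹ min⁻¹)
    X → Zo (0.2562 min⁻¹)

The flask gives 1.1 for E, 1.0 for X and 4.59% of the charge for teal. At equal Z made, the ochre rate stands at 1.5 times the violet rate, and its X charge at 1.50 times. The E slope times the charges gives 0.0793 M min⁻¹ for the violet flask, against a rate of Z of 0.083 M min⁻¹ at the point where the orders are measured, and 0.159 M min⁻¹ for the blue flask, against 0.17 M min⁻¹ at that point.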